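**Target 18:** [(2S,3R,4R)-2-(3,4-dihydroxyphenyl)-4-[(4-hydroxy-3-methoxyphenyl)methyl]oxolan-3-yl]methyl acetate, COc1cc(C[C@H]2CO[C@H](c3ccc(O)c(O)c3)[C@H]2COC(C)=O)ccc1O

## The problem

Compound 18 is a single tetrahydrofuran ring (O1, C2–C5) with a catechol ring on C2, an acetoxymethyl group on C3, a 4-hydroxy-3-methoxybenzyl group on C4 and an unsubstituted CH2 at C5. The three contiguous stereocentres are 2S,3R,4R: the aryl group is trans to the C3 arm, and the C3 and C4 arms are cis. That cis relation is the less stable one, so it has to be set kinetically and must never sit next to a free, enolisable carbonyl. An external element can set C4; C3 follows if both ring bonds are made on one face of a cis-alkene; C2 can then be steered by the bicyclic shape of the intermediate. The C2–O1 bond is a para-oxygenated benzylic ether that ionises in acid (epimerisation) and can be hydrogenolysed. The free catechol is sensitive to air and base. The acetate does not survive hydride, organometallics or base and must end on the only aliphatic hydroxyl beside three phenols. The phenols therefore stay masked until the last step and are freed under neutral conditions. The enabling feature is that O1 is flanked by C2 and C5, both bonded to the C3–C4 unit, and that C3 and C4 each carry one exocyclic carbon at a different oxidation level. The ring is thus the (3+2) adduct of a C2–O1–C5 carbonyl ylide and a cis-alkene whose ends bear a carboxyl-level and an aldehyde-level carbon, that is, a 5-alkoxybutenolide.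

## Retrosynthesis

**18 to 17.** The three aryl O–benzyl bonds and the exocyclic benzylic C–O bond of the C4 arm are cut together. Diacetate 17 carries the final acetate before any phenol is free, so the two hydroxyls of its precursor need no differentiation. The forward hydrogenolysis has to remove the acyclic benzylic acetate and spare the ring C2–O1 bond.

**17 to 16 to 14 + 9.** Diol 16 is cut at the aryl–carbon bond of the C4 arm. This gives bicyclic lactol 14 and the aryl Grignard reagent 15, made from bromide 9, itself the benzyl ether of phenol 8. Lactol 14 holds the two arms cis in a 3,7-dioxabicyclo[3.3.0]octane and masks the aldehyde, so C4 is never α to a free carbonyl. Wittig chemistry would add one carbon too many; aryl addition followed by deoxygenation gives the correct chain length.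

**14 to 12 to 11.** Lactol 14 comes from ester acetal 12 by hydride reduction and hydrolysis (through 13). Ester acetal 12 comes from lactone acetal 11 by acidic methanolysis, which opens the pseudo-ester and releases the auxiliary. Direct hydride reduction of 11 would bring both carbons to the alcohol level and lose their distinction; methanolysis first keeps the former acetal carbon at the aldehyde level.

**11 to 4 + 7 (through 10).** Bonds C2–C3 and C4–C5 are cut, giving butenolide 4 and carbonyl ylide 10, which is generated from silyl chloromethyl ether 7. This one cut removes the ring and all three ring stereocentres. The forward step needs attack anti to the menthyloxy group, the CH2 terminus on the β-carbon, and the aryl group exo.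

**7 to 6 to 5.** The chloromethyl ether comes from α-silyl alcohol 6, made by silyl transfer to aldehyde 5. A dimethylphenylsilyl group replaces trimethylsilyl because it can be delivered to an aromatic aldehyde under neutral copper catalysis without Brook rearrangement; it leaves as the fluorosilane in the same way.

**4 to 2 + 3, and 2 to 1.** The butenolide is the (+)-menthyl acetal of 5-hydroxyfuranone 2, obtained by photo-oxygenation of furfural 1. Crystallisation sets the acetal centre.

## Roads not taken

**Alternative 1: anodic oxidation and quinone methide cycloetherification.**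
- Cut: O1–C2, leading back to the open-chain diol A2.
- Forward key step: two-electron anodic oxidation of the catechol of A2 gives the ortho-quinone, which tautomerises to the para-quinone methide. The hydroxyl on the C4 arm then adds 5-exo to C2 and gives the deacetyl compound A1.
- Merits: no phenol protection at the key stage, no benzylic deoxygenation, and C3/C4 come from well-known acyclic chemistry.
- Weak points: A1 still carries a catechol that oxidises at about the same potential as A2, so over-oxidation is built in. The ortho-quinone can also be attacked on the ring or oligomerise before it tautomerises. C2 is set only by the preference of the ring closure. The last step must acetylate one aliphatic hydroxyl beside three phenols.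
- Comparison: this road is better in protecting-group economy. The chosen plan sets against it that every intermediate is protected, that the acetate is placed before the phenols are freed, and that the ring and its three centres are made in one step.

**Alternative 2: aryl carbene and enal (4+1).**
- Cut: O1–C2 and C2–C3, leading back to the Z-enal A4 and the aryldiazomethane A5.
- Forward key step: a copper carbene from A5 (for example with Cu(MeCN)4PF6) adds to the carbonyl oxygen of A4. The vinyl carbonyl ylide closes by 1,5-electrocyclisation to dihydrofuran A3.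
- Merits: the whole skeleton is assembled in one step, and the C4 arm is already at the CH2 level.
- Weak points: the ylide has probably left the metal before it cyclises, so absolute control is doubtful. The donor-only diazo compound is prone to dimerise, and the Z-enal to isomerise. C4 is still missing and must be set by hydrogenating the enol ether, where the C3 arm and the C2 aryl group lie on opposite faces and steer in opposite directions, in a molecule full of hydrogenolysable bonds.
- Comparison: this road is shorter after the key step and needs no auxiliary removal. The chosen plan sets against it a crystalline auxiliary with separable diastereomers and a C3/C4 cis relation that follows from the mechanism.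

**Alternative 3: furan-derived cyclopropane and retro-aldol lactonisation.**
- Cut: O1–C5 as a lactone; the C2 aryl group enters earlier by addition to a cyclopropane carbaldehyde.
- Forward key step: Ba(OH)2 cleaves the oxalate of A7, the cyclopropanol opens by retro-aldol, and the C2 hydroxyl lactonises to the trans lactone aldehyde A6.
- Merits: each reaction has close precedent, the absolute configuration comes from a catalytic cyclopropanation, and the C2/C3 trans relation is secure.
- Weak points: in A6, C5 is a carbonyl and C4 a bare CH2. The C4 arm would have to be introduced cis to C3 although lactone enolate alkylation gives trans. The lactone must later be reduced to the ether with Lewis acid beside the labile C2–O1 bond, and the aldehyde needs protection meanwhile.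
- Comparison: this road is better in precedent and uses a catalyst in place of a stoichiometric auxiliary. The chosen plan sets against it that C5 arrives as CH2 and C4 arrives substituted and cis, with far fewer steps after the key step.

Key step: step 6

Remark: O1 and C2–C5 denote the tetrahydrofuran atoms of 18 in all compounds. The lactol carbon of 14 and the aryl carbinol carbon of 16 and 17 are epimer mixtures without consequence, since that carbon ends as CH2.

## Route

Step 1
Reactants: 1 furfural
Product: 2 5-hydroxyfuran-2(5H)-one (racemic)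
Conditions: O2, methylene blue (cat.), visible light, MeOH, rt
Reagents that add atoms: oxygen, O=O
Why: Singlet-oxygen (4+2) photo-oxygenation of the furan gives an endoperoxide that fragments in methanol with loss of the formyl carbon as methyl formate, a standard preparation of this pseudo-acid.

Step 2
Reactants: 2 5-hydroxyfuran-2(5H)-one; 3 (+)-menthol, (1S,2R,5S)-5-methyl-2-(propan-2-yl)cyclohexan-1-ol
Product: 4 (5S)-5-{[(1S,2R,5S)-5-methyl-2-(propan-2-yl)cyclohexyl]oxy}furan-2(5H)-one
Conditions: CSA (cat.), toluene, reflux, Dean–Stark; crystallisation from petroleum ether, mother liquor re-equilibrated with CSA and recrystallised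
Reagents that add atoms: none
Why: Acid-catalysed acetalisation of the lactol; the two acetal epimers interconvert under acid and the 5S epimer of the (+)-menthyl series (mirror image of the familiar 5R epimer from (−)-menthol) should crystallise, so the centre is set by crystallisation-induced diastereomer transformation.

Step 3
Reactants: 5 3,4-bis(benzyloxy)benzaldehyde
Product: 6 rac-[3,4-bis(benzyloxy)phenyl][dimethyl(phenyl)silyl]methanol
Conditions: Me2PhSi–Bpin, CuCl (5 mol %), 1,3-bis(2,6-diisopropylphenyl)imidazolium chloride (5 mol %), NaOtBu (12 mol %), THF, rt; aq. NH4Cl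
Reagents that add atoms: (dimethylphenylsilyl)boronic acid pinacol ester, CC1(C)OB(OC1(C)C)[Si](C)(C)c1ccccc1
Why: Copper-catalysed 1,2-addition of a silyl nucleophile from a Si–B reagent to an aldehyde, the O-boryl ether being hydrolysed on work-up; the neutral conditions avoid the Brook rearrangement that threatens α-silyl benzylic alkoxides of alkali metals, and the racemic centre is erased in the ylide.

Step 4
Reactants: 6 rac-[3,4-bis(benzyloxy)phenyl][dimethyl(phenyl)silyl]methanol
Product: 7 rac-{[3,4-bis(benzyloxy)phenyl](chloromethoxy)methyl}(dimethyl)phenylsilane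
Conditions: (CH2O)n, Me3SiCl, CH2Cl2, 0 °C to rt; volatiles removed, used crude
Reagents that add atoms: paraformaldehyde (as formaldehyde), C=O; chlorotrimethylsilane, C[Si](C)(C)Cl
Why: Standard chloromethylation of an alcohol through the hemiformal, whose hydroxyl is exchanged for chloride by the chlorosilane; the moisture-sensitive product is not purified.

Step 5
Reactants: 8 4-bromo-2-methoxyphenol
Product: 9 1-(benzyloxy)-4-bromo-2-methoxybenzene
Conditions: BnBr, K2CO3, DMF, rt
Reagents that add atoms: benzyl bromide, BrCc1ccccc1
Why: Williamson ether synthesis on a phenol; the benzyl group matches those of the catechol so that all three leave together at the end.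

Step 6
Reactants: 7 rac-{[3,4-bis(benzyloxy)phenyl](chloromethoxy)methyl}(dimethyl)phenylsilane; 4 (5S)-5-menthyloxyfuran-2(5H)-one
Product: 11 (3S,3aR,6S,6aS)-6-[3,4-bis(benzyloxy)phenyl]-3-{[(1S,2R,5S)-5-methyl-2-(propan-2-yl)cyclohexyl]oxy}tetrahydro-1H,3H-furo[3,4-c]furan-1-one, via carbonyl ylide 10 (not isolated)
Conditions: CsF (3 equiv, dried), MeCN, rt; 7 (1.5 equiv) added slowly to 4 and CsF
Reagents that add atoms: none
Why: Fluoride attacks silicon of 7 and chloride leaves from the chloromethyl carbon (1,3-elimination), giving the non-stabilised carbonyl ylide 10, which adds across the C3=C4 bond of 4 in a concerted, asynchronous 1,3-dipolar (3+2) cycloaddition that forms C4–C5 and C2–C3. The closest known reaction type is the CsF-induced cycloaddition of carbonyl ylides from α-silyl α'-chloro ethers to acrylates, maleates and other electron-poor alkenes, together with the anti-selective dipolar additions known for 5-alkoxyfuranones. The tetrahydrofuran ring closes by intermolecular (3+2) annulation, both bonds being made suprafacially on one face of the cis-alkene, so the new ring is necessarily cis-fused to the lactone. C4 (position 3a) is set by the 5S acetal centre, whose menthyloxy group shields its own face; C3 (position 6a) follows from suprafacial addition; C2 (position 6) is set by the exo approach that keeps the aryl group on the convex side, away from the lactone ring. Regioselectivity is needed and should be secured twofold: the small, more nucleophilic CH2 terminus bonds in advance to the electrophilic β-carbon next to the bulky acetal, while the aryl-bearing terminus, which can carry oxocarbenium character stabilised by the 4-benzyloxy group, closes on the α-carbon. Slow addition of 7 keeps the ylide concentration low against its collapse to the aryl oxirane, and adducts of any acetal-epimerised 4 are diastereomers that chromatography or crystallisation removes.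

Step 7
Reactants: 11 the cycloadduct
Product: 12 methyl (2S,3S,4R)-2-[3,4-bis(benzyloxy)phenyl]-4-(dimethoxymethyl)oxolane-3-carboxylate
Conditions: HCl (0.5 M) in MeOH, rt to 40 °C; NaHCO3 quench
Reagents that add atoms: methanol, CO
Why: Acid-catalysed methanolysis of the pseudo-ester: acetal exchange and ring opening give the normal methyl ester and the dimethyl acetal and release (+)-menthol for recovery; no ring stereocentre takes part, and the acid is kept dilute to spare the C2 benzylic ether.

Step 8
Reactants: 12 the ester acetal
Product: 14 (3aR,4S,6aR)-4-[3,4-bis(benzyloxy)phenyl]tetrahydro-1H,3H-furo[3,4-c]furan-1-ol (both anomers), via hydroxy acetal 13 (not isolated)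
Conditions: LiAlH4, THF, 0 °C; then 1 M aq. HCl, THF, rt
Reagents that add atoms: water, O
Why: Hydride reduction of the ester leaves acetal and benzyl ethers untouched; acetal hydrolysis then frees the aldehyde, which the cis hydroxymethyl group traps at once as the bicyclic lactol, so C4 is never next to a free aldehyde.

Step 9
Reactants: 9 1-(benzyloxy)-4-bromo-2-methoxybenzene; 14 the lactol
Product: 16 {(2S,3R,4R)-2-[3,4-bis(benzyloxy)phenyl]-4-{[4-(benzyloxy)-3-methoxyphenyl](hydroxy)methyl}oxolan-3-yl}methanol (carbinol epimers), via arylmagnesium bromide 15 (not isolated)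
Conditions: 9, Mg, THF, 40 °C; then 14 (3.5 equiv of 15 per 14), THF, 0 °C to rt; aq. NH4Cl
Reagents that add atoms: none
Why: Grignard addition to the open hydroxy-aldehyde form of a lactol, well known for furofuran-type lactols; the first equivalent deprotonates the lactol, and the new carbinol centre need not be controlled because it becomes CH2.

Step 10
Reactants: 16 the diol
Product: 17 {(2S,3R,4R)-4-{(acetyloxy)[4-(benzyloxy)-3-methoxyphenyl]methyl}-2-[3,4-bis(benzyloxy)phenyl]oxolan-3-yl}methyl acetate
Conditions: Ac2O, pyridine, DMAP (cat.), CH2Cl2, rt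
Reagents that add atoms: acetic anhydride, CC(=O)OC(C)=O
Why: Exhaustive acylation places the final primary acetate and turns the benzylic hydroxyl into a leaving group for hydrogenolysis, with no need to tell the two hydroxyls apart.

Step 11
Reactants: 17 the diacetate
Product: 18 [(2S,3R,4R)-2-(3,4-dihydroxyphenyl)-4-[(4-hydroxy-3-methoxyphenyl)methyl]oxolan-3-yl]methyl acetate
Conditions: H2 (1 atm), Pd/C (10 wt % palladium on carbon), EtOAc–EtOH, rt; worked up under argon
Reagents that add atoms: none
Why: Catalytic hydrogenolysis cleaves the three benzyl ethers and the acyclic benzylic acetate, a much better leaving group than the ring ether oxygen, while the primary acetate is inert; no stereocentre is touched and both carbinol epimers converge on the CH2 group.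

## Compound list

1 | furfural | O=Cc1ccco1 | starting material
2 | 5-hydroxyfuran-2(5H)-one (racemic) | O=C1C=CC(O)O1 | intermediate
3 | (+)-menthol, (1S,2R,5S)-5-methyl-2-(propan-2-yl)cyclohexan-1-ol | C[C@H]1CC[C@@H]([C@H](C1)O)C(C)C | starting material
4 | (5S)-5-{[(1S,2R,5S)-5-methyl-2-(propan-2-yl)cyclohexyl]oxy}furan-2(5H)-one | O=C1C=C[C@@H](O[C@H]2C[C@@H](C)CC[C@@H]2C(C)C)O1 | intermediate
5 | 3,4-bis(benzyloxy)benzaldehyde | O=Cc1ccc(OCc2ccccc2)c(OCc2ccccc2)c1 | starting material
6 | rac-[3,4-bis(benzyloxy)phenyl][dimethyl(phenyl)silyl]methanol | C[Si](C)(c1ccccc1)C(O)c1ccc(OCc2ccccc2)c(OCc2ccccc2)c1 | intermediate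
7 | rac-{[3,4-bis(benzyloxy)phenyl](chloromethoxy)methyl}(dimethyl)phenylsilane | C[Si](C)(c1ccccc1)C(OCCl)c1ccc(OCc2ccccc2)c(OCc2ccccc2)c1 | intermediate
8 | 4-bromo-2-methoxyphenol | COc1cc(Br)ccc1O | starting material
9 | 1-(benzyloxy)-4-bromo-2-methoxybenzene | COc1cc(Br)ccc1OCc1ccccc1 | intermediate
10 | carbonyl ylide ArCH=O(+)–CH2(−), Ar = 3,4-bis(benzyloxy)phenyl | [CH2-][O+]=Cc1ccc(OCc2ccccc2)c(OCc2ccccc2)c1 | intermediate (not isolated)
11 | (3S,3aR,6S,6aS)-6-[3,4-bis(benzyloxy)phenyl]-3-{[(1S,2R,5S)-5-methyl-2-(propan-2-yl)cyclohexyl]oxy}tetrahydro-1H,3H-furo[3,4-c]furan-1-one | O=C1O[C@H](O[C@H]3C[C@@H](C)CC[C@@H]3C(C)C)[C@H]2CO[C@H](c3ccc(OCc4ccccc4)c(OCc4ccccc4)c3)[C@@H]12 | intermediate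
12 | methyl (2S,3S,4R)-2-[3,4-bis(benzyloxy)phenyl]-4-(dimethoxymethyl)oxolane-3-carboxylate | COC(OC)[C@H]1CO[C@H](c2ccc(OCc3ccccc3)c(OCc3ccccc3)c2)[C@H]1C(=O)OC | intermediate
13 | [(2S,3R,4R)-2-[3,4-bis(benzyloxy)phenyl]-4-(dimethoxymethyl)oxolan-3-yl]methanol | COC(OC)[C@H]1CO[C@H](c2ccc(OCc3ccccc3)c(OCc3ccccc3)c2)[C@H]1CO | intermediate (not isolated)
14 | (3aR,4S,6aR)-4-[3,4-bis(benzyloxy)phenyl]tetrahydro-1H,3H-furo[3,4-c]furan-1-ol (both anomers) | OC1[C@H]2CO[C@H](c3ccc(OCc4ccccc4)c(OCc4ccccc4)c3)[C@H]2CO1 | intermediate
15 | [4-(benzyloxy)-3-methoxyphenyl]magnesium bromide | COc1cc([Mg]Br)ccc1OCc1ccccc1 | intermediate (not isolated)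
16 | {(2S,3R,4R)-2-[3,4-bis(benzyloxy)phenyl]-4-{[4-(benzyloxy)-3-methoxyphenyl](hydroxy)methyl}oxolan-3-yl}methanol (carbinol epimers) | COc1cc(C(O)[C@H]2CO[C@H](c3ccc(OCc4ccccc4)c(OCc4ccccc4)c3)[C@H]2CO)ccc1OCc1ccccc1 | intermediate
17 | {(2S,3R,4R)-4-{(acetyloxy)[4-(benzyloxy)-3-methoxyphenyl]methyl}-2-[3,4-bis(benzyloxy)phenyl]oxolan-3-yl}methyl acetate | COc1cc(C(OC(C)=O)[C@H]2CO[C@H](c3ccc(OCc4ccccc4)c(OCc4ccccc4)c3)[C@H]2COC(C)=O)ccc1OCc1ccccc1 | intermediate
18 | [(2S,3R,4R)-2-(3,4-dihydroxyphenyl)-4-[(4-hydroxy-3-methoxyphenyl)methyl]oxolan-3-yl]methyl acetate | COc1cc(C[C@H]2CO[C@H](c3ccc(O)c(O)c3)[C@H]2COC(C)=O)ccc1O | target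

## Step count and risks

Total: 11 steps. Longest linear sequence: 8 steps (5 through steps 3, 4, 6, 7, 8, 9, 10, 11; the same length from 1 through steps 1, 2, 6–11).

**Step 6 (key step).** The most likely failure is loss of control over the orientation of the unsymmetrical dipole: erosion of regiochemistry, or endo approach of the aryl group. The two ylide termini differ only modestly, and the aryl group lies far from the acetal centre. The short-lived ylide may also collapse before the moderately electrophilic butenolide captures it.

Fallback (sets out from 2 and 5, returns at 18): the ring is closed through O1–C2 by the classical lignan sequence. In this mapping the acetal carbon becomes C5, so the enantiomeric auxiliary is required.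
- Acetalisation of 2 with (−)-menthol gives (5R)-5-[(1R,2S,5R)-menthyloxy]furan-2(5H)-one F1.
- 2-[4-(Benzyloxy)-3-methoxyphenyl]-1,3-dithiane F2 is made from 4-(benzyloxy)-3-methoxybenzaldehyde and propane-1,3-dithiol with BF3·OEt2. Its lithio derivative (n-BuLi, THF, −78 °C) adds to the β-carbon of F1 anti to the menthyloxy group, and the enolate is trapped with 5 to give the trans,trans aldol adduct F3.
- NiCl2·6H2O/NaBH4 removes the sulfur to give the benzyl lactone F4.
- LiAlH4 gives the triol F5 with loss of menthol.
- CSA in CH2Cl2 ionises the benzylic alcohol, and the hydroxymethyl group on the remote carbon closes the ring trans to give the tribenzyl alcohol F6.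
- Acetylation gives the tribenzyl ether acetate F7, and brief hydrogenolysis (H2, Pd/C) gives 18.

**Step 4.** The HCl set free may ionise the electron-rich benzylic C–O bond (chloride substitution at the carbinol carbon) or chloromethylate the dialkoxyarene, since the aryl group activates both.

Fallback (from 6, returns at 7): Me2S and (BzO)2 in MeCN at 0 °C give the methylthiomethyl ether F8 under near-neutral conditions. SO2Cl2 in CH2Cl2 at −78 °C then converts it into 7.

**Step 7.** The C2–O1 benzylic ether may ionise (epimerisation at C2 or capture by methanol), or the opening may stop at the methoxy lactone. The acetal exchange needs acid of about the strength at which a para-alkoxybenzyl ether begins to ionise.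

Fallback (from 11, returns at 14): the two carbons are differentiated by sterics, without acid.
- LiAlH4 reduces 11 to the diol F9 with loss of menthol.
- TEMPO (cat.) and PhI(OAc)2 in CH2Cl2 oxidise the less hindered hydroxymethyl group (on C4, remote from the aryl-bearing C2) and carry it on to the transposed lactone F10.
- i-Bu2AlH in CH2Cl2 at −78 °C reduces F10 to 14.

**Step 11.** Over-reduction may cleave the ring C2–O1 bond once the catechol is free, or the benzylic acetate may be cleaved incompletely. Both are para-oxygenated benzylic C–O bonds that differ only in leaving group.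

Fallback (from 16, returns at 18): the benzylic oxygen is removed by radical chemistry before any hydrogenation.
- AcCl and 2,4,6-collidine in CH2Cl2 at −78 °C acetylate the primary hydroxyl only, giving the monoacetate F11.
- PhOC(S)Cl, pyridine and DMAP give the phenyl thionocarbonate F12.
- Barton–McCombie deoxygenation (Bu3SnH, AIBN, toluene, 90 °C) gives the tribenzyl ether acetate F7, the compound also reached in the fallback for step 6.
- Short hydrogenolysis (H2, Pd/C, EtOAc) then removes only the benzyl ethers and gives 18.

## Further compounds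

F1 | step 6 | (5R)-5-{[(1R,2S,5R)-5-methyl-2-(propan-2-yl)cyclohexyl]oxy}furan-2(5H)-one | O=C1C=C[C@H](O[C@@H]2C[C@H](C)CC[C@H]2C(C)C)O1
F2 | step 6 | 2-[4-(benzyloxy)-3-methoxyphenyl]-1,3-dithiane | COc1cc(C2SCCCS2)ccc1OCc1ccccc1
F3 | step 6 | 3,4-trans-4,5-trans-3-{[3,4-bis(benzyloxy)phenyl](hydroxy)methyl}-4-{2-[4-(benzyloxy)-3-methoxyphenyl]-1,3-dithian-2-yl}-5-[(1R,2S,5R)-menthyloxy]dihydrofuran-2(3H)-one (carbinol epimers) | O=C1O[C@@H](O[C@@H]2C[C@H](C)CC[C@H]2C(C)C)[C@H](C2(c3ccc(OCc4ccccc4)c(OC)c3)SCCCS2)[C@H]1C(O)c1ccc(OCc2ccccc2)c(OCc2ccccc2)c1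
F4 | step 6 | 3,4-trans-4,5-trans-4-[4-(benzyloxy)-3-methoxybenzyl]-3-{[3,4-bis(benzyloxy)phenyl](hydroxy)methyl}-5-[(1R,2S,5R)-menthyloxy]dihydrofuran-2(3H)-one (carbinol epimers) | O=C1O[C@@H](O[C@@H]2C[C@H](C)CC[C@H]2C(C)C)[C@H](Cc2ccc(OCc3ccccc3)c(OC)c2)[C@H]1C(O)c1ccc(OCc2ccccc2)c(OCc2ccccc2)c1
F5 | step 6 | (2R,3R)-2-[4-(benzyloxy)-3-methoxybenzyl]-3-{[3,4-bis(benzyloxy)phenyl](hydroxy)methyl}butane-1,4-diol (carbinol epimers) | OC[C@H](Cc1ccc(OCc2ccccc2)c(OC)c1)[C@H](CO)C(O)c1ccc(OCc2ccccc2)c(OCc2ccccc2)c1
F6 | step 6 | {(2S,3R,4R)-4-[4-(benzyloxy)-3-methoxybenzyl]-2-[3,4-bis(benzyloxy)phenyl]oxolan-3-yl}methanol | COc1cc(C[C@H]2CO[C@H](c3ccc(OCc4ccccc4)c(OCc4ccccc4)c3)[C@H]2CO)ccc1OCc1ccccc1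
F7 | step 6 | {(2S,3R,4R)-4-[4-(benzyloxy)-3-methoxybenzyl]-2-[3,4-bis(benzyloxy)phenyl]oxolan-3-yl}methyl acetate | COc1cc(C[C@H]2CO[C@H](c3ccc(OCc4ccccc4)c(OCc4ccccc4)c3)[C@H]2COC(C)=O)ccc1OCc1ccccc1
F8 | step 4 | rac-{[3,4-bis(benzyloxy)phenyl][(methylsulfanyl)methoxy]methyl}(dimethyl)phenylsilane | C[Si](C)(c1ccccc1)C(OCSC)c1ccc(OCc2ccccc2)c(OCc2ccccc2)c1
F9 | step 7 | [(2S,3R,4S)-2-[3,4-bis(benzyloxy)phenyl]oxolane-3,4-diyl]dimethanol | OC[C@H]1CO[C@H](c2ccc(OCc3ccccc3)c(OCc3ccccc3)c2)[C@H]1CO
F10 | step 7 | (3aR,4S,6aR)-4-[3,4-bis(benzyloxy)phenyl]tetrahydro-1H,3H-furo[3,4-c]furan-1-one | O=C1[C@H]2CO[C@H](c3ccc(OCc4ccccc4)c(OCc4ccccc4)c3)[C@H]2CO1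
F11 | step 11 | {(2S,3R,4R)-2-[3,4-bis(benzyloxy)phenyl]-4-{[4-(benzyloxy)-3-methoxyphenyl](hydroxy)methyl}oxolan-3-yl}methyl acetate (carbinol epimers) | COc1cc(C(O)[C@H]2CO[C@H](c3ccc(OCc4ccccc4)c(OCc4ccccc4)c3)[C@H]2COC(C)=O)ccc1OCc1ccccc1
F12 | step 11 | {(2S,3R,4R)-2-[3,4-bis(benzyloxy)phenyl]-4-{[4-(benzyloxy)-3-methoxyphenyl][(phenoxycarbonothioyl)oxy]methyl}oxolan-3-yl}methyl acetate (carbinol epimers) | COc1cc(C(OC(=S)Oc2ccccc2)[C@H]2CO[C@H](c3ccc(OCc4ccccc4)c(OCc4ccccc4)c3)[C@H]2COC(C)=O)ccc1OCc1ccccc1
A1 | alternative 1 | [(2S,3R,4R)-2-(3,4-dihydroxyphenyl)-4-[(4-hydroxy-3-methoxyphenyl)methyl]oxolan-3-yl]methanol | COc1cc(C[C@H]2CO[C@H](c3ccc(O)c(O)c3)[C@H]2CO)ccc1O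
A2 | alternative 1 | (2R,3R)-2-(3,4-dihydroxybenzyl)-3-(4-hydroxy-3-methoxybenzyl)butane-1,4-diol | COc1cc(C[C@@H](CO)[C@H](CO)Cc2ccc(O)c(O)c2)ccc1O
A3 | alternative 2 | trans-4-[4-(benzyloxy)-3-methoxybenzyl]-2-[3,4-bis(benzyloxy)phenyl]-3-{[(tert-butyldimethylsilyl)oxy]methyl}-2,3-dihydrofuran | COc1cc(CC2=CO[C@H](c3ccc(OCc4ccccc4)c(OCc4ccccc4)c3)[C@H]2CO[Si](C)(C)C(C)(C)C)ccc1OCc1ccccc1
A4 | alternative 2 | (Z)-2-[4-(benzyloxy)-3-methoxybenzyl]-4-[(tert-butyldimethylsilyl)oxy]but-2-enal | O=C/C(Cc1ccc(OCc2ccccc2)c(OC)c1)=C\CO[Si](C)(C)C(C)(C)C
A5 | alternative 2 | [3,4-bis(benzyloxy)phenyl]diazomethane | [N-]=[N+]=Cc1ccc(OCc2ccccc2)c(OCc2ccccc2)c1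
A6 | alternative 3 | trans-5-[3,4-bis(benzyloxy)phenyl]-4-formyldihydrofuran-2(3H)-one | O=C1C[C@H](C=O)[C@@H](c2ccc(OCc3ccccc3)c(OCc3ccccc3)c2)O1
A7 | alternative 3 | ethyl 2-{[3,4-bis(benzyloxy)phenyl](hydroxy)methyl}-3-[(methoxyoxalyl)oxy]cyclopropane-1-carboxylate (oxalate and carbinol arm cis, ester trans) | CCOC(=O)[C@H]1[C@H](OC(=O)C(=O)OC)[C@@H]1[C@H](O)c1ccc(OCc2ccccc2)c(OCc2ccccc2)c1
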